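A rate in molar per second divided by another rate in the same unit leaves a bare number, and where both rates run on incoming ligand, [incoming ligand] cancels from that number as well.

    starting complex + incoming ligand → leaving ligand + complex with one exchanged (k1 = 0.0195 M⁻¹ s⁻¹)
    complex with one exchanged + incoming ligand → leaving ligand + complex with two exchanged (k2 = 0.0437 M⁻¹ s⁻¹)
    complex with two exchanged + incoming ligand → leaving ligand + complex with three exchanged (k3 = 0.0525 M⁻¹ s⁻¹)
    complex with one exchanged + capture agent → trapped intermediate (k4 = 0.0122 M⁻¹ s⁻¹)

| setting | Monday's | Saturday's | Sunday's |
|---|---|---|---|
| starting complex | 0.076 M | 0.076 M | 0.076 M |
| incoming ligand | 0.0600 M (fed, over 4.0 min) | 0.100 M (fed, over 4.0 min) | 0.150 M (fed, over 4.0 min) |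
| capture agent | 0.0760 M | 0.0760 M | 0.0760 M |
| time | 30 min | 30 min | 30 min |

- [complex with two exchanged] at the end for Monday's, Saturday's, Sunday's, in this order
- how the row runs (rises all the way / hardly changes / falls all the way / rises, then falls / falls, then rises)

The complex with two exchanged is made by the second step and lost by the third, and both steps run on incoming ligand. Loss over gain therefore contains no [incoming ligand]. The constant of the third step over that of the second, 1.20, is the selectivity factor, and loss over gain is this factor times [complex with two exchanged]/[complex with one exchanged]. So [complex with two exchanged] stops growing when that concentration ratio reaches 0.833, and it falls beyond that point.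

Three settings can be turned, and by hand they act as follows.

The ligand charge comes first. Monday's flask holds 0.789 ligand per starting complex, while the complex with two exchanged takes two, so by hand more ligand should raise the row at first. Sunday's flask holds about twice the starting complex, and the third step has the larger constant. More of the complex should therefore have passed on by then. My reckoning commits to a row that rises, then falls, but it gives no end values.

The feed comes second. In Monday's flask it lasts 4.0 min, less than the 9.9 min half-life of the starting complex by the first step with the whole charge counted at once. By hand, dosing bit by bit should therefore change little.

The capture agent comes third. In Monday's flask it removes the complex with one exchanged with a half-life of 12 min, slower than the 4.4 min of the second step with the whole ligand charge counted at once. It lowers [complex with one exchanged] and leaves the selectivity factor as it is.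

The forecast gives 0.0071 M, 0.009 M and 0.0076 M, a row that rises, then falls, and it puts the drop on Sunday's flask “because more has moved on to the three-exchanged complex”. Unlike my reckoning, it commits to numbers.

The flasks give 0.00715 M, 0.00896 M and 0.00756 M, so the row rises, then falls. The local order in ligand is 0.75 around Monday's charge and −1.0 around Sunday's. With the selectivity factor, loss over gain for the complex with two exchanged stands at 1.12 at the end of Monday's flask and 1.68 at the end of Sunday's, both above one, so the end values lie past the top. Sunday's complex with two exchanged goes from 9.95% of the starting complex charged to 5.04% after 300 min, and Monday's from 9.40% to 8.94%.

The numbers of this flask come from no measurement; no experiment stands behind them.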